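## Retrosynthetic overview

- The only ring, the 19-membered lactam, is closed late by a Pd-catalysed intramolecular N-arylation (N–C20) of a primary Z-enamide with an aryl chloride; the C7 carbamate and desilylation follow.
- The seco chain is cut at C7–C8: chelation-controlled addition of a Z-alkenyl metal (C8–C15 plus arene) to an α-methoxy aldehyde (C1–C7).
- The alkenyl iodide comes from Z-iodo-olefination, Z-crotylboration (C10, C11) and a CuH/Pd hydroarylation that joins C15 to the arene and sets C14.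
- The arene comes from 3-chlorophenol by Ir-catalysed C–H borylation and iodination; both chiral chains (C12 and C6) come from one epoxide made from (R)-glycidol.

Assumption: the SMILES is read literally, i.e. 2Z, 8Z (C7 and C10 cis on C8=C9), 6S,7S,10S,11R,12S,14R. Atoms are numbered as in geldanamycin: C1 amide carbonyl to C15 benzylic CH2, C16–C21 arene, C18 bearing OH, C20 bearing N.

## Route

Step 1
Reactants: 1 3-chlorophenol
Product: 2 (3-chlorophenoxy)triisopropylsilane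
Conditions: TIPSCl, imidazole, DMF, rt
Reagents that add atoms: triisopropylsilyl chloride CC(C)[Si](Cl)(C(C)C)C(C)C
Why: Standard O-silylation of a phenol; the aryl TIPS ether survives the bases, oxidants and organometallics used later.

Step 2
Reactants: 2 (3-chlorophenoxy)triisopropylsilane
Product: 3 2-[3-chloro-5-(triisopropylsilyloxy)phenyl]-4,4,5,5-tetramethyl-1,3,2-dioxaborolane
Conditions: [Ir(OMe)(cod)]2 (1.5 mol%), 4,4'-di-tert-butyl-2,2'-bipyridine (3 mol%), B2pin2 (1.0 equiv), hexane, 60 °C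
Reagents that add atoms: bis(pinacolato)diboron CC1(C)OB(OC1(C)C)B1OC(C)(C)C(C)(C)O1
Why: Iridium-catalysed aromatic C–H borylation under steric control; C5–H is the only C–H without an ortho substituent, so the 1,3,5-pattern forms selectively.

Step 3
Reactants: 3 2-[3-chloro-5-(triisopropylsilyloxy)phenyl]-4,4,5,5-tetramethyl-1,3,2-dioxaborolane
Product: 4 (3-chloro-5-iodophenoxy)triisopropylsilane
Conditions: CuI (10 mol%), 1,10-phenanthroline (20 mol%), KI (1.5 equiv), MeOH/H2O 4:1, air, 80 °C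
Reagents that add atoms: potassium iodide [K+].[I-]
Why: Copper-catalysed oxidative iododeboronation (ipso substitution at the C–B bond) gives an iodide that reacts far faster than the chloride in later Pd chemistry.

Step 4
Reactants: 5 (R)-glycidol
Product: 6 (S)-2-[(4-methoxybenzyloxy)methyl]oxirane
Conditions: NaH, PMBCl, n-Bu4NI (cat.), THF/DMF, 0 °C → rt
Reagents that add atoms: 4-methoxybenzyl chloride COc1ccc(CCl)cc1
Why: Williamson etherification; the stereocentre is untouched (R becomes S only through the CIP priorities).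

Step 5
Reactants: 6 (S)-2-[(4-methoxybenzyloxy)methyl]oxirane
Product: 7 (S)-1-(4-methoxybenzyloxy)-4-methylpent-4-en-2-ol
Conditions: CH2=C(Me)MgBr (1.5 equiv), CuI (10 mol%), THF, −30 → 0 °C
Reagents that add atoms: isopropenylmagnesium bromide CC(=C)[Mg]Br
Why: Copper-catalysed SN2 opening of the terminal epoxide at its CH2 carbon; the carbinol centre (future C12) keeps its configuration.

Step 6
Reactants: 7 (S)-1-(4-methoxybenzyloxy)-4-methylpent-4-en-2-ol
Product: 8 1-methoxy-4-{[(2S)-2-methoxy-4-methylpent-4-enyl]oxymethyl}benzene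
Conditions: NaH, MeI, THF/DMF, 0 °C → rt
Reagents that add atoms: iodomethane CI
Why: Williamson O-methylation installs the C12 methoxy group without change at the stereocentre.

Step 7
Reactants: 8 1-methoxy-4-{[(2S)-2-methoxy-4-methylpent-4-enyl]oxymethyl}benzene; 4 (3-chloro-5-iodophenoxy)triisopropylsilane
Product: 9 {3-chloro-5-[(2R,4S)-4-methoxy-5-(4-methoxybenzyloxy)-2-methylpentyl]phenoxy}triisopropylsilane
Conditions: Cu(OAc)2 (5 mol%), (R)-DTBM-SEGPHOS (5.5 mol%), [Pd(cinnamyl)Cl]2 (2 mol%), BrettPhos (4.4 mol%), MePh2SiH (2 equiv), NaOSiMe3 (2 equiv), THF, 40 °C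
Reagents that add atoms: none
Why: CuH/Pd dual-catalysed anti-Markovnikov hydroarylation of a 1,1-disubstituted alkene: ligand-controlled hydrocupration delivers H to C14 (ligand antipode chosen for 14R, to be confirmed on the first run), the primary alkylcopper transmetalates to the arylpalladium iodide formed selectively at C–I, and reductive elimination forms C15–aryl with the chloride intact.

Step 8
Reactants: 9 {3-chloro-5-[(2R,4S)-4-methoxy-5-(4-methoxybenzyloxy)-2-methylpentyl]phenoxy}triisopropylsilane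
Product: 10 (2S,4R)-5-[3-chloro-5-(triisopropylsilyloxy)phenyl]-2-methoxy-4-methylpentan-1-ol
Conditions: DDQ (1.3 equiv), CH2Cl2/pH 7 buffer 10:1, 0 °C → rt
Reagents that add atoms: none
Why: Oxidative cleavage of the PMB ether; aryl silyl ether, methyl ether and aryl chloride are inert to DDQ.

Step 9
Reactants: 10 (2S,4R)-5-[3-chloro-5-(triisopropylsilyloxy)phenyl]-2-methoxy-4-methylpentan-1-ol
Product: 11 (2S,4R)-5-[3-chloro-5-(triisopropylsilyloxy)phenyl]-2-methoxy-4-methylpentanal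
Conditions: DMP (1.3 equiv), CH2Cl2, 0 °C → rt (used crude)
Reagents that add atoms: none
Why: Dess–Martin oxidation under near-neutral conditions gives the α-methoxy aldehyde without epimerising C12.

Step 10
Reactants: 11 (2S,4R)-5-[3-chloro-5-(triisopropylsilyloxy)phenyl]-2-methoxy-4-methylpentanal
Product: 12 (3S,4R,5S,7R)-8-[3-chloro-5-(triisopropylsilyloxy)phenyl]-5-methoxy-3,7-dimethyloct-1-en-4-ol
Conditions: (Z)-crotyl-Bpin (1.5 equiv), 4 Å MS, toluene, −78 °C → rt; aq. NaHCO3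
Reagents that add atoms: (Z)-crotylboronic acid pinacol ester C/C=C\CB1OC(C)(C)C(C)(C)O1
Why: Hoffmann–Roush crotylboration through a closed chair transition state: the Z-crotyl unit gives the 10,11-syn pair and Felkin–Anh/Cornforth attack on the Re face of the α-methoxy aldehyde gives 11,12-anti, i.e. 10S,11R.

Step 11
Reactants: 12 (3S,4R,5S,7R)-8-[3-chloro-5-(triisopropylsilyloxy)phenyl]-5-methoxy-3,7-dimethyloct-1-en-4-ol
Product: 13 (3S,4R,5S,7R)-4-(tert-butyldimethylsilyloxy)-8-[3-chloro-5-(triisopropylsilyloxy)phenyl]-5-methoxy-3,7-dimethyloct-1-ene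
Conditions: TBSOTf, 2,6-lutidine, CH2Cl2, −78 → 0 °C
Reagents that add atoms: tert-butyldimethylsilyl triflate CC(C)(C)[Si](C)(C)OS(=O)(=O)C(F)(F)F
Why: Silyl triflate silylation of the hindered C11 alcohol; no stereocentre is involved.

Step 12
Reactants: 13 (3S,4R,5S,7R)-4-(tert-butyldimethylsilyloxy)-8-[3-chloro-5-(triisopropylsilyloxy)phenyl]-5-methoxy-3,7-dimethyloct-1-ene
Product: 15 (2R,3R,4S,6R)-3-(tert-butyldimethylsilyloxy)-7-[3-chloro-5-(triisopropylsilyloxy)phenyl]-4-methoxy-2,6-dimethylheptanal, via ozonide 14 (not isolated)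
Conditions: O3, CH2Cl2, −78 °C; then PPh3, −78 °C → rt
Reagents that add atoms: ozone [O-][O+]=O
Why: Ozonolysis of the only alkene with reductive work-up; the α-methyl aldehyde (C9) is used at once to avoid epimerisation at C10.

Step 13
Reactants: 15 (2R,3R,4S,6R)-3-(tert-butyldimethylsilyloxy)-7-[3-chloro-5-(triisopropylsilyloxy)phenyl]-4-methoxy-2,6-dimethylheptanal
Product: 16 (2Z,4S,5R,6S,8R)-5-(tert-butyldimethylsilyloxy)-9-[3-chloro-5-(triisopropylsilyloxy)phenyl]-2-iodo-6-methoxy-4,8-dimethylnon-2-ene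
Conditions: EtPPh3I, n-BuLi, THF, rt; I2, −78 °C; NaN(SiMe3)2, −78 °C; then 15, −78 → −20 °C
Reagents that add atoms: ethyltriphenylphosphonium iodide CC[P+](c1ccccc1)(c1ccccc1)c1ccccc1.[I-]; iodine II
Why: Stork–Zhao-type Wittig olefination with the α-iodo ylide Ph3P=C(I)Me; the kinetically formed cis-oxaphosphetane puts iodine cis to the C10 chain, giving the Z-iodoalkene that fixes the 8Z geometry.

Step 14
Reactants: 6 (S)-2-[(4-methoxybenzyloxy)methyl]oxirane
Product: 17 (S)-1-(4-methoxybenzyloxy)hex-5-en-2-ol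
Conditions: CH2=CHCH2MgBr (1.5 equiv), CuI (10 mol%), THF, −40 → 0 °C
Reagents that add atoms: allylmagnesium bromide C=CC[Mg]Br
Why: Copper-catalysed epoxide opening at the terminal carbon; the carbinol centre becomes C6 with unchanged configuration.

Step 15
Reactants: 17 (S)-1-(4-methoxybenzyloxy)hex-5-en-2-ol
Product: 18 1-methoxy-4-{[(2S)-2-methoxyhex-5-enyl]oxymethyl}benzene
Conditions: NaH, MeI, THF/DMF, 0 °C → rt
Reagents that add atoms: iodomethane CI
Why: Williamson O-methylation installs the C6 methoxy group without change at the stereocentre.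

Step 16
Reactants: 18 1-methoxy-4-{[(2S)-2-methoxyhex-5-enyl]oxymethyl}benzene
Product: 20 (S)-4-methoxy-5-(4-methoxybenzyloxy)pentanal, via ozonide 19 (not isolated)
Conditions: O3, pyridine, CH2Cl2, −78 °C; then PPh3, −78 °C → rt
Reagents that add atoms: ozone [O-][O+]=O
Why: Ozonolysis of the terminal alkene, stopped at the first blue tinge so the PMB ring is not attacked, gives the C3 aldehyde.

Step 17
Reactants: 20 (S)-4-methoxy-5-(4-methoxybenzyloxy)pentanal
Product: 21 methyl (2Z,6S)-6-methoxy-7-(4-methoxybenzyloxy)hept-2-enoate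
Conditions: (CF3CH2O)2P(O)CH2CO2Me, KN(SiMe3)2, 18-crown-6, THF, −78 °C
Reagents that add atoms: methyl 2-[bis(2,2,2-trifluoroethoxy)phosphoryl]acetate COC(=O)CP(=O)(OCC(F)(F)F)OCC(F)(F)F
Why: Still–Gennari variant of the Horner–Wadsworth–Emmons reaction; fast, irreversible collapse of the syn adduct of the electron-poor phosphonate gives the 2Z enoate.

Step 18
Reactants: 21 methyl (2Z,6S)-6-methoxy-7-(4-methoxybenzyloxy)hept-2-enoate
Product: 22 methyl (2Z,6S)-7-hydroxy-6-methoxyhept-2-enoate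
Conditions: DDQ (1.3 equiv), CH2Cl2/pH 7 buffer 10:1, 0 °C → rt
Reagents that add atoms: none
Why: Oxidative PMB cleavage; the electron-poor Z-enoate is not touched by DDQ.

Step 19
Reactants: 22 methyl (2Z,6S)-7-hydroxy-6-methoxyhept-2-enoate
Product: 23 methyl (2Z,6S)-6-methoxy-7-oxohept-2-enoate
Conditions: DMP (1.3 equiv), CH2Cl2, 0 °C → rt (used crude)
Reagents that add atoms: none
Why: Dess–Martin oxidation gives the α-methoxy aldehyde (C7) without epimerising C6 or isomerising the Z-enoate.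

Step 20
Reactants: 16 (2Z,4S,5R,6S,8R)-5-(tert-butyldimethylsilyloxy)-9-[3-chloro-5-(triisopropylsilyloxy)phenyl]-2-iodo-6-methoxy-4,8-dimethylnon-2-ene; 23 methyl (2Z,6S)-6-methoxy-7-oxohept-2-enoate
Product: 26 methyl (2Z,6S,7S,8Z,10S,11R,12S,14R)-11-(tert-butyldimethylsilyloxy)-15-[3-chloro-5-(triisopropylsilyloxy)phenyl]-7-hydroxy-6,12-dimethoxy-8,10,14-trimethylpentadeca-2,8-dienoate, via alkenyllithium 24 (not isolated), via alkenylmagnesium bromide 25 (not isolated)
Conditions: t-BuLi (2.0 equiv), Et2O, −78 °C; MgBr2·OEt2, −78 °C; then 23, CH2Cl2, −78 °C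
Reagents that add atoms: none
Why: Iodine–lithium exchange with retention of the Z geometry (the aryl chloride does not exchange), transmetalation to magnesium and Cram-chelate 1,2-addition in which Mg bridges the aldehyde oxygen and the C6 methoxy group, so the alkenyl group enters anti to the C5 chain and gives the 6,7-syn alcohol (7S).

Step 21
Reactants: 26 methyl (2Z,6S,7S,8Z,10S,11R,12S,14R)-11-(tert-butyldimethylsilyloxy)-15-[3-chloro-5-(triisopropylsilyloxy)phenyl]-7-hydroxy-6,12-dimethoxy-8,10,14-trimethylpentadeca-2,8-dienoate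
Product: 27 methyl (2Z,6S,7S,8Z,10S,11R,12S,14R)-11-(tert-butyldimethylsilyloxy)-15-[3-chloro-5-(triisopropylsilyloxy)phenyl]-6,12-dimethoxy-8,10,14-trimethyl-7-(triethylsilyloxy)pentadeca-2,8-dienoate
Conditions: TESOTf, 2,6-lutidine, CH2Cl2, −78 °C
Reagents that add atoms: triethylsilyl triflate CC[Si](CC)(CC)OS(=O)(=O)C(F)(F)F
Why: Silylation caps the C7 hydroxyl so it can neither add to C3 (oxa-Michael) nor be arylated later, with a group more labile than the C11 TBS ether.

Step 22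
Reactants: 27 methyl (2Z,6S,7S,8Z,10S,11R,12S,14R)-11-(tert-butyldimethylsilyloxy)-15-[3-chloro-5-(triisopropylsilyloxy)phenyl]-6,12-dimethoxy-8,10,14-trimethyl-7-(triethylsilyloxy)pentadeca-2,8-dienoate
Product: 28 (2Z,6S,7S,8Z,10S,11R,12S,14R)-11-(tert-butyldimethylsilyloxy)-15-[3-chloro-5-(triisopropylsilyloxy)phenyl]-6,12-dimethoxy-8,10,14-trimethyl-7-(triethylsilyloxy)pentadeca-2,8-dienamide
Conditions: Me3Al (3 equiv), NH4Cl (3 equiv), toluene, 0 → 50 °C
Reagents that add atoms: ammonium chloride [NH4+].[Cl-]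
Why: Weinreb aminolysis: the aluminium amide made in situ converts the methyl ester directly into the primary amide without Brønsted base, so the 2Z geometry is kept.

Step 23
Reactants: 28 (2Z,6S,7S,8Z,10S,11R,12S,14R)-11-(tert-butyldimethylsilyloxy)-15-[3-chloro-5-(triisopropylsilyloxy)phenyl]-6,12-dimethoxy-8,10,14-trimethyl-7-(triethylsilyloxy)pentadeca-2,8-dienamide
Product: 29 19-membered lactam (N–C20 closed) of configuration (2Z,6S,7S,8Z,10S,11R,12S,14R) carrying 6,12-dimethoxy, 8,10,14-trimethyl, 7-triethylsilyloxy, 11-tert-butyldimethylsilyloxy and 18-triisopropylsilyloxy groups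
Conditions: Pd2(dba)3 (5 mol%), t-BuBrettPhos (12 mol%), K3PO4 (2 equiv), toluene (0.002 M), 90 °C
Reagents that add atoms: none
Why: Proposed new method: palladium-catalysed macrocyclising N-arylation of a primary amide by an unactivated aryl chloride to close a 19-membered ansa-lactam, in which zerovalent palladium carrying the bulky biaryl phosphine inserts into the C20–Cl bond, the primary amide binds through nitrogen and is deprotonated by K3PO4, and C–N reductive elimination from the divalent arylpalladium amidate is forced by the ligand while high dilution and the two Z-alkenes favour ring closure over oligomerisation; the closest known reactions are the intermolecular Pd-catalysed amidation of aryl chlorides with primary amides (Buchwald–Hartwig type) and the copper-mediated intramolecular amidation of aryl bromides (Goldberg type) used for related benzenoid ansamycin lactams.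

Step 24
Reactants: 29 19-membered lactam carrying 7-triethylsilyloxy, 11-tert-butyldimethylsilyloxy and 18-triisopropylsilyloxy groups
Product: 30 19-membered lactam with free 7-hydroxyl, 11-tert-butyldimethylsilyloxy and 18-triisopropylsilyloxy groups (configuration unchanged)
Conditions: PPTS (0.2 equiv), MeOH/CH2Cl2, 0 °C
Reagents that add atoms: none
Why: Acid-catalysed methanolysis removes the allylic TES ether selectively; the hindered TBS ether and the aryl TIPS ether react much more slowly.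

Step 25
Reactants: 30 19-membered lactam with free 7-hydroxyl, 11-tert-butyldimethylsilyloxy and 18-triisopropylsilyloxy groups
Product: 32 7-O-carbamoyl 19-membered lactam with 11-tert-butyldimethylsilyloxy and 18-triisopropylsilyloxy groups, via trichloroacetyl carbamate 31 (not isolated)
Conditions: Cl3CC(O)NCO, CH2Cl2, 0 °C; then K2CO3, MeOH, 0 °C
Reagents that add atoms: trichloroacetyl isocyanate O=C=NC(=O)C(Cl)(Cl)Cl
Why: Kočovský carbamoylation: the alcohol adds to the highly electrophilic isocyanate and mild methanolysis removes the trichloroacetyl group, leaving the primary carbamate with C7 untouched.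

Step 26
Reactants: 32 7-O-carbamoyl 19-membered lactam with 11-tert-butyldimethylsilyloxy and 18-triisopropylsilyloxy groups
Product: 33 CNP0263527.1 (target)
Conditions: HF·pyridine, pyridine, THF, 0 °C → rt
Reagents that add atoms: none
Why: Fluoride-mediated cleavage of the aryl TIPS and C11 TBS ethers under buffered conditions that leave the carbamate, the Z-enamide and all stereocentres unchanged.

## Compound list

1 | 3-chlorophenol | Oc1cccc(Cl)c1 | starting material
2 | (3-chlorophenoxy)triisopropylsilane | CC(C)[Si](Oc1cccc(Cl)c1)(C(C)C)C(C)C | intermediate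
3 | 2-[3-chloro-5-(triisopropylsilyloxy)phenyl]-4,4,5,5-tetramethyl-1,3,2-dioxaborolane | CC(C)[Si](Oc1cc(Cl)cc(c1)B1OC(C)(C)C(C)(C)O1)(C(C)C)C(C)C | intermediate
4 | (3-chloro-5-iodophenoxy)triisopropylsilane | CC(C)[Si](Oc1cc(Cl)cc(I)c1)(C(C)C)C(C)C | intermediate
5 | (R)-glycidol | OC[C@@H]1CO1 | starting material
6 | (S)-2-[(4-methoxybenzyloxy)methyl]oxirane | COc1ccc(COC[C@@H]2CO2)cc1 | intermediate
7 | (S)-1-(4-methoxybenzyloxy)-4-methylpent-4-en-2-ol | COc1ccc(COC[C@@H](O)CC(C)=C)cc1 | intermediate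
8 | 1-methoxy-4-{[(2S)-2-methoxy-4-methylpent-4-enyl]oxymethyl}benzene | COc1ccc(COC[C@@H](OC)CC(C)=C)cc1 | intermediate
9 | {3-chloro-5-[(2R,4S)-4-methoxy-5-(4-methoxybenzyloxy)-2-methylpentyl]phenoxy}triisopropylsilane | COc1ccc(COC[C@@H](OC)C[C@H](C)Cc2cc(Cl)cc(O[Si](C(C)C)(C(C)C)C(C)C)c2)cc1 | intermediate
10 | (2S,4R)-5-[3-chloro-5-(triisopropylsilyloxy)phenyl]-2-methoxy-4-methylpentan-1-ol | OC[C@@H](OC)C[C@H](C)Cc1cc(Cl)cc(O[Si](C(C)C)(C(C)C)C(C)C)c1 | intermediate
11 | (2S,4R)-5-[3-chloro-5-(triisopropylsilyloxy)phenyl]-2-methoxy-4-methylpentanal | O=C[C@@H](OC)C[C@H](C)Cc1cc(Cl)cc(O[Si](C(C)C)(C(C)C)C(C)C)c1 | intermediate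
12 | (3S,4R,5S,7R)-8-[3-chloro-5-(triisopropylsilyloxy)phenyl]-5-methoxy-3,7-dimethyloct-1-en-4-ol | C=C[C@H](C)[C@@H](O)[C@@H](OC)C[C@H](C)Cc1cc(Cl)cc(O[Si](C(C)C)(C(C)C)C(C)C)c1 | intermediate
13 | (3S,4R,5S,7R)-4-(tert-butyldimethylsilyloxy)-8-[3-chloro-5-(triisopropylsilyloxy)phenyl]-5-methoxy-3,7-dimethyloct-1-ene | C=C[C@H](C)[C@@H](O[Si](C)(C)C(C)(C)C)[C@@H](OC)C[C@H](C)Cc1cc(Cl)cc(O[Si](C(C)C)(C(C)C)C(C)C)c1 | intermediate
14 | ozonide of 13 (3-substituted 1,2,4-trioxolane, acetal carbon undefined) | C[C@@H](C1OCOO1)[C@@H](O[Si](C)(C)C(C)(C)C)[C@@H](OC)C[C@H](C)Cc1cc(Cl)cc(O[Si](C(C)C)(C(C)C)C(C)C)c1 | intermediate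
15 | (2R,3R,4S,6R)-3-(tert-butyldimethylsilyloxy)-7-[3-chloro-5-(triisopropylsilyloxy)phenyl]-4-methoxy-2,6-dimethylheptanal | O=C[C@H](C)[C@@H](O[Si](C)(C)C(C)(C)C)[C@@H](OC)C[C@H](C)Cc1cc(Cl)cc(O[Si](C(C)C)(C(C)C)C(C)C)c1 | intermediate
16 | (2Z,4S,5R,6S,8R)-5-(tert-butyldimethylsilyloxy)-9-[3-chloro-5-(triisopropylsilyloxy)phenyl]-2-iodo-6-methoxy-4,8-dimethylnon-2-ene | I/C(C)=C\[C@H](C)[C@@H](O[Si](C)(C)C(C)(C)C)[C@@H](OC)C[C@H](C)Cc1cc(Cl)cc(O[Si](C(C)C)(C(C)C)C(C)C)c1 | intermediate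
17 | (S)-1-(4-methoxybenzyloxy)hex-5-en-2-ol | COc1ccc(COC[C@@H](O)CCC=C)cc1 | intermediate
18 | 1-methoxy-4-{[(2S)-2-methoxyhex-5-enyl]oxymethyl}benzene | COc1ccc(COC[C@@H](OC)CCC=C)cc1 | intermediate
19 | ozonide of 18 (3-substituted 1,2,4-trioxolane, acetal carbon undefined) | COc1ccc(COC[C@@H](OC)CCC2OCOO2)cc1 | intermediate
20 | (S)-4-methoxy-5-(4-methoxybenzyloxy)pentanal | COc1ccc(COC[C@@H](OC)CCC=O)cc1 | intermediate
21 | methyl (2Z,6S)-6-methoxy-7-(4-methoxybenzyloxy)hept-2-enoate | COc1ccc(COC[C@@H](OC)CC/C=C\C(=O)OC)cc1 | intermediate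
22 | methyl (2Z,6S)-7-hydroxy-6-methoxyhept-2-enoate | OC[C@@H](OC)CC/C=C\C(=O)OC | intermediate
23 | methyl (2Z,6S)-6-methoxy-7-oxohept-2-enoate | O=C[C@@H](OC)CC/C=C\C(=O)OC | intermediate
24 | (Z)-alkenyllithium from 16 (Li in place of I at C8) | [Li]/C(C)=C\[C@H](C)[C@@H](O[Si](C)(C)C(C)(C)C)[C@@H](OC)C[C@H](C)Cc1cc(Cl)cc(O[Si](C(C)C)(C(C)C)C(C)C)c1 | intermediate
25 | (Z)-alkenylmagnesium bromide from 24 (MgBr at C8) | Br[Mg]/C(C)=C\[C@H](C)[C@@H](O[Si](C)(C)C(C)(C)C)[C@@H](OC)C[C@H](C)Cc1cc(Cl)cc(O[Si](C(C)C)(C(C)C)C(C)C)c1 | intermediate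
26 | methyl (2Z,6S,7S,8Z,10S,11R,12S,14R)-11-(tert-butyldimethylsilyloxy)-15-[3-chloro-5-(triisopropylsilyloxy)phenyl]-7-hydroxy-6,12-dimethoxy-8,10,14-trimethylpentadeca-2,8-dienoate | COC(=O)/C=C\CC[C@H](OC)[C@@H](O)/C(C)=C\[C@H](C)[C@@H](O[Si](C)(C)C(C)(C)C)[C@@H](OC)C[C@H](C)Cc1cc(Cl)cc(O[Si](C(C)C)(C(C)C)C(C)C)c1 | intermediate
27 | methyl (2Z,6S,7S,8Z,10S,11R,12S,14R)-11-(tert-butyldimethylsilyloxy)-15-[3-chloro-5-(triisopropylsilyloxy)phenyl]-6,12-dimethoxy-8,10,14-trimethyl-7-(triethylsilyloxy)pentadeca-2,8-dienoate | COC(=O)/C=C\CC[C@H](OC)[C@@H](O[Si](CC)(CC)CC)/C(C)=C\[C@H](C)[C@@H](O[Si](C)(C)C(C)(C)C)[C@@H](OC)C[C@H](C)Cc1cc(Cl)cc(O[Si](C(C)C)(C(C)C)C(C)C)c1 | intermediate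
28 | (2Z,6S,7S,8Z,10S,11R,12S,14R)-11-(tert-butyldimethylsilyloxy)-15-[3-chloro-5-(triisopropylsilyloxy)phenyl]-6,12-dimethoxy-8,10,14-trimethyl-7-(triethylsilyloxy)pentadeca-2,8-dienamide | NC(=O)/C=C\CC[C@H](OC)[C@@H](O[Si](CC)(CC)CC)/C(C)=C\[C@H](C)[C@@H](O[Si](C)(C)C(C)(C)C)[C@@H](OC)C[C@H](C)Cc1cc(Cl)cc(O[Si](C(C)C)(C(C)C)C(C)C)c1 | intermediate
29 | 19-membered lactam (2Z,6S,7S,8Z,10S,11R,12S,14R) with 7-OTES, 11-OTBS and 18-OTIPS | CO[C@H]1C[C@H](C)Cc2cc(O[Si](C(C)C)(C(C)C)C(C)C)cc(c2)NC(=O)/C=C\CC[C@H](OC)[C@@H](O[Si](CC)(CC)CC)/C(C)=C\[C@H](C)[C@H]1O[Si](C)(C)C(C)(C)C | intermediate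
30 | 19-membered lactam with 7-OH, 11-OTBS and 18-OTIPS | CO[C@H]1C[C@H](C)Cc2cc(O[Si](C(C)C)(C(C)C)C(C)C)cc(c2)NC(=O)/C=C\CC[C@H](OC)[C@@H](O)/C(C)=C\[C@H](C)[C@H]1O[Si](C)(C)C(C)(C)C | intermediate
31 | 7-O-(N-trichloroacetylcarbamoyl) lactam with 11-OTBS and 18-OTIPS | CO[C@H]1C[C@H](C)Cc2cc(O[Si](C(C)C)(C(C)C)C(C)C)cc(c2)NC(=O)/C=C\CC[C@H](OC)[C@@H](OC(=O)NC(=O)C(Cl)(Cl)Cl)/C(C)=C\[C@H](C)[C@H]1O[Si](C)(C)C(C)(C)C | intermediate
32 | 7-O-carbamoyl lactam with 11-OTBS and 18-OTIPS | CO[C@H]1C[C@H](C)Cc2cc(O[Si](C(C)C)(C(C)C)C(C)C)cc(c2)NC(=O)/C=C\CC[C@H](OC)[C@@H](OC(N)=O)/C(C)=C\[C@H](C)[C@H]1O[Si](C)(C)C(C)(C)C | intermediate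
33 | CNP0263527.1: (2Z,6S,7S,8Z,10S,11R,12S,14R)-7-carbamoyloxy-11,18-dihydroxy-6,12-dimethoxy-8,10,14-trimethyl 19-membered ansa-lactam | CO[C@H]1C[C@H](C)Cc2cc(O)cc(c2)NC(=O)/C=C\CC[C@H](OC)[C@@H](OC(N)=O)/C(C)=C\[C@H](C)[C@H]1O | target

## Step count and risks

Total step count: 26.

Longest linear sequence: 17 steps (steps 4–13, then 20–26, from 5; the chain from 1 through steps 1–3, 7–13 and 20–26 is equally long).

**Step 23 (proposed new Pd macrocyclisation).** Risks are oligomerisation, slow oxidative addition at high dilution and Z to E drift of the enamide at 90 °C. The fallback uses known chemistry, sets out from 27 and comes back at 29. The aryl chloride of ester 27 is aminated with benzophenone imine (Pd2(dba)3, XPhos, Cs2CO3, toluene, 100 °C) to the N-aryl benzophenone imine F4. NH2OH·HCl and NaOAc in MeOH cleave it to the aniline ester F5. Me3SnOH in 1,2-dichloroethane at 70 °C hydrolyses the methyl ester to the amino acid F6. A classical high-dilution macrolactamisation (BOP-Cl, i-Pr2NEt, toluene, 80 °C) then closes the amide bond instead of the aryl–N bond and gives 29.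

**Step 20 (fragment union).** Risks are incomplete chelation control at C7 and side reactions of the organolithium. The fallback sets out from 16 and 23 and comes back at 26. A Nozaki–Hiyama–Kishi coupling (CrCl2 4 equiv, NiCl2 1 mol%, DMSO/THF, rt) tolerates the aryl chloride and the enoate but gives 26 mixed with its C7 epimer F2. The mixture is oxidised with DMP to the single Z-enone F3. Reduction under Felkin–Anh, non-chelating control with K[(s-Bu)3BH] in THF at −78 °C returns the 6,7-syn alcohol 26.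

**Step 7 (CuH/Pd hydroarylation).** Risks are low diastereoselectivity at C14 in the mismatched sense, reduction of the aryl iodide and some reaction at C–Cl. The fallback sets out from 8 and 4 and comes back at 9. Alkene 8 is hydroborated enantioselectively with pinacolborane under CuH catalysis (CuCl, (R)-DTBM-SEGPHOS, KOt-Bu, THF, rt) to the primary alkyl pinacol boronate F1, with C14 set in a separate step. F1 is then coupled with aryl iodide 4 by a B-alkyl Suzuki–Miyaura reaction (Pd(OAc)2, RuPhos, K3PO4, toluene/H2O, 80 °C; iodide reacts before chloride) to give 9.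

Further compounds

F1 | step 7 | 2-[(2R,4S)-4-methoxy-5-(4-methoxybenzyloxy)-2-methylpentyl]-4,4,5,5-tetramethyl-1,3,2-dioxaborolane | COc1ccc(COC[C@@H](OC)C[C@H](C)CB2OC(C)(C)C(C)(C)O2)cc1
F2 | step 20 | methyl (2Z,6S,7R,8Z,10S,11R,12S,14R)-11-(tert-butyldimethylsilyloxy)-15-[3-chloro-5-(triisopropylsilyloxy)phenyl]-7-hydroxy-6,12-dimethoxy-8,10,14-trimethylpentadeca-2,8-dienoate (C7 epimer of 26) | COC(=O)/C=C\CC[C@H](OC)[C@H](O)/C(C)=C\[C@H](C)[C@@H](O[Si](C)(C)C(C)(C)C)[C@@H](OC)C[C@H](C)Cc1cc(Cl)cc(O[Si](C(C)C)(C(C)C)C(C)C)c1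
F3 | step 20 | methyl (2Z,6S,8Z,10S,11R,12S,14R)-11-(tert-butyldimethylsilyloxy)-15-[3-chloro-5-(triisopropylsilyloxy)phenyl]-6,12-dimethoxy-8,10,14-trimethyl-7-oxopentadeca-2,8-dienoate | COC(=O)/C=C\CC[C@H](OC)C(=O)/C(C)=C\[C@H](C)[C@@H](O[Si](C)(C)C(C)(C)C)[C@@H](OC)C[C@H](C)Cc1cc(Cl)cc(O[Si](C(C)C)(C(C)C)C(C)C)c1
F4 | step 23 | N-(diphenylmethylene)aniline analogue of 27 (N=CPh2 in place of Cl at C20) | COC(=O)/C=C\CC[C@H](OC)[C@@H](O[Si](CC)(CC)CC)/C(C)=C\[C@H](C)[C@@H](O[Si](C)(C)C(C)(C)C)[C@@H](OC)C[C@H](C)Cc1cc(N=C(c2ccccc2)c2ccccc2)cc(O[Si](C(C)C)(C(C)C)C(C)C)c1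
F5 | step 23 | aniline analogue of 27 (NH2 in place of Cl at C20) | COC(=O)/C=C\CC[C@H](OC)[C@@H](O[Si](CC)(CC)CC)/C(C)=C\[C@H](C)[C@@H](O[Si](C)(C)C(C)(C)C)[C@@H](OC)C[C@H](C)Cc1cc(N)cc(O[Si](C(C)C)(C(C)C)C(C)C)c1
F6 | step 23 | seco amino acid (C1 carboxylic acid of F5) | OC(=O)/C=C\CC[C@H](OC)[C@@H](O[Si](CC)(CC)CC)/C(C)=C\[C@H](C)[C@@H](O[Si](C)(C)C(C)(C)C)[C@@H](OC)C[C@H](C)Cc1cc(N)cc(O[Si](C(C)C)(C(C)C)C(C)C)c1
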